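The target is a 1,2-diarylpropane-1,3-diol (C1 carbinol carbon on guaiacyl ring A, C2 bearing syringyl ring B and C3H2OH). Everything rests on disconnecting the C1–O bond: C1 is benzylic, para to the ring A ether oxygen, and its oxygen sits 1,3 to the C3 oxygen. A DDQ hydride abstraction from the C1 methylene, with capture of the cation by a tert-butyl carbonate on C3, should therefore close a trans-1,3-dioxan-2-one and set C1 from C2 in one operation. The precursor is the (S)-2,3-diarylpropyl tert-butyl carbonate, ring A benzylated (donor) and ring B acetylated (deactivated), reached by Perkin condensation and asymmetric hydrogenation.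

Key step: step 5

Remark: O-benzylvanillin 1 and homosyringic acid 2 are taken as purchased; the (R) ligand in step 2 is assigned by analogy with (E)-2-alkyl-2-alkenoic acids (same face, priority swap for an α-aryl group), and its antipode is used if a first run shows the opposite sense.

Step 1
Reactants: 1 4-(benzyloxy)-3-methoxybenzaldehyde (O-benzylvanillin); 2 4-hydroxy-3,5-dimethoxyphenylacetic acid (homosyringic acid)
Product: 4 (E)-2-(4-acetoxy-3,5-dimethoxyphenyl)-3-[4-(benzyloxy)-3-methoxyphenyl]prop-2-enoic acid, via O-acetylhomosyringic acetic anhydride 3 (not isolated)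
Conditions: Ac2O (4 equiv), Et3N (2 equiv), 110 °C; then H2O, 60 °C (no alkaline work-up); crystallisation
Reagents that add atoms: acetic anhydride, CC(=O)OC(C)=O
Why: Perkin condensation, in which the phenol is acetylated first, the enolate of mixed anhydride 3 adds to aldehyde 1, and acyl transfer with loss of acetate gives the conjugated acid, whose E isomer (aryl groups cis) is the usual thermodynamic product.

Step 2
Reactants: 4 (E)-2-(4-acetoxy-3,5-dimethoxyphenyl)-3-[4-(benzyloxy)-3-methoxyphenyl]prop-2-enoic acid
Product: 5 (2S)-2-(4-acetoxy-3,5-dimethoxyphenyl)-3-[4-(benzyloxy)-3-methoxyphenyl]propanoic acid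
Conditions: H2 (20 bar), Ru(OAc)2[(R)-H8-BINAP] (1 mol %), degassed MeOH, 30 °C
Reagents that add atoms: none
Why: Carboxylate-directed Noyori-type asymmetric hydrogenation of the trisubstituted acrylic acid should deliver H2 to one enantioface of the C=C bond bound to ruthenium through the carboxylate, the (R) ligand being expected to set C2 as S, while the homogeneous catalyst leaves the benzyl ether and the aryl acetate alone.

Step 3
Reactants: 5 (2S)-2-(4-acetoxy-3,5-dimethoxyphenyl)-3-[4-(benzyloxy)-3-methoxyphenyl]propanoic acid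
Product: 6 4-[(2S)-1-[4-(benzyloxy)-3-methoxyphenyl]-3-hydroxypropan-2-yl]-2,6-dimethoxyphenyl acetate
Conditions: BH3·SMe2 (1.3 equiv), THF, 0 °C → rt; then MeOH
Reagents that add atoms: none
Why: Borane reduces the free carboxylic acid through an acyloxyborane far faster than it attacks the aryl acetate or the benzyl ether (chemoselective borane reduction of an acid), and C2 is not enolised, so its configuration is kept.

Step 4
Reactants: 6 4-[(2S)-1-[4-(benzyloxy)-3-methoxyphenyl]-3-hydroxypropan-2-yl]-2,6-dimethoxyphenyl acetate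
Product: 7 tert-butyl (2S)-2-(4-acetoxy-3,5-dimethoxyphenyl)-3-[4-(benzyloxy)-3-methoxyphenyl]propyl carbonate
Conditions: Boc2O (1.5 equiv), DMAP (0.1 equiv), CH2Cl2, 0 °C → rt
Reagents that add atoms: di-tert-butyl dicarbonate, CC(C)(C)OC(=O)OC(=O)OC(C)(C)C
Why: DMAP-catalysed O-tert-butoxycarbonylation of the primary alcohol with Boc2O should give the mixed carbonate quickly at low temperature, before any acetyl transfer from the aryl acetate can compete.

Step 5
Reactants: 7 tert-butyl (2S)-2-(4-acetoxy-3,5-dimethoxyphenyl)-3-[4-(benzyloxy)-3-methoxyphenyl]propyl carbonate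
Product: 10 (4S,5S)-4-[4-(benzyloxy)-3-methoxyphenyl]-5-(4-acetoxy-3,5-dimethoxyphenyl)-1,3-dioxan-2-one, via para-alkoxybenzyl cation 8 (not isolated), via tert-butoxydioxanylium ion 9 (not isolated)
Conditions: DDQ (1.3 equiv), 2,6-dichloropyridine (2 equiv), 4 Å MS, ClCH2CH2Cl (0.02 M), 0 °C → rt
Reagents that add atoms: none
Why: Proposed new method: DDQ forms a charge-transfer complex with ring A and abstracts hydride from C1–H, the only C–H bond para to an ether oxygen, to give the quinone-methide-like cation 8, whose C1 is attacked by the carbonyl oxygen of the C3 tert-butyl carbonate to give ion 9, which sheds isobutene and leaves the 1,3-dioxan-2-one. The closest known reaction types are DDQ-mediated oxidative benzylic C–H cyclisations of electron-rich alkylarenes onto tethered oxygen nucleophiles and the capture of carbocations by tert-butyl carbonates to give cyclic carbonates, but their combination on a plain benzylic methylene is not established. The six-membered ring closes in a 6-exo-trig mode onto the cationic C1, whose C=C bond to ring A stays outside the new ring. The new stereocentre C1 is controlled by C2: in the chair-like transition state the ring B substituent on C2 and the planar ring A cation at C1 both lie equatorial, which leads to the trans (4S,5S) carbonate, and reversible ionisation of the benzylic C1–O bond would convert any cis isomer into it. The step needs site selectivity for C1–H over C2–H and over the OCH2Ph group, which the para-ether activation by ring A secures because the methoxy groups of ring B are meta to C2 and its para oxygen is acylated (this also disfavours a hydride shift from C2). It also needs ring closure to outrun loss of the C2 proton to a stilbene, which is why it is run cold, dilute and with no base stronger than 2,6-dichloropyridine.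

Step 6
Reactants: 10 (4S,5S)-4-[4-(benzyloxy)-3-methoxyphenyl]-5-(4-acetoxy-3,5-dimethoxyphenyl)-1,3-dioxan-2-one
Product: 11 (1S,2S)-1-[4-(benzyloxy)-3-methoxyphenyl]-2-(4-hydroxy-3,5-dimethoxyphenyl)propane-1,3-diol
Conditions: K2CO3 (0.3 equiv), MeOH, 0 °C → rt; then aq. NH4Cl
Reagents that add atoms: none
Why: Methoxide transesterification (methanolysis of the cyclic carbonate and of the aryl acetate) attacks only carbonyl carbons, so both stereocentres are untouched, and because ring A is still benzylated no phenoxide para to C1 can expel the carbonate as a quinone methide.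

Step 7
Reactants: 11 (1S,2S)-1-[4-(benzyloxy)-3-methoxyphenyl]-2-(4-hydroxy-3,5-dimethoxyphenyl)propane-1,3-diol
Product: 12 (1S,2S)-1-(4-hydroxy-3-methoxyphenyl)-2-(4-hydroxy-3,5-dimethoxyphenyl)propane-1,3-diol
Conditions: H2 (1 atm), Pd/C (10 wt %), EtOAc–EtOH, rt, stopped at full conversion
Reagents that add atoms: none
Why: Hydrogenolysis of the aryl benzyl ether over palladium in a neutral solvent is much faster than cleavage of the benzylic C1–OH bond, so both stereocentres should survive.

Compound list
1 | 4-(benzyloxy)-3-methoxybenzaldehyde (O-benzylvanillin) | COc1cc(C=O)ccc1OCc1ccccc1 | starting material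
2 | 4-hydroxy-3,5-dimethoxyphenylacetic acid (homosyringic acid) | COc1cc(CC(=O)O)cc(OC)c1O | starting material
3 | acetic 2-(4-acetoxy-3,5-dimethoxyphenyl)acetic anhydride (formed in the flask) | COc1cc(CC(=O)OC(C)=O)cc(OC)c1OC(C)=O | intermediate
4 | (E)-2-(4-acetoxy-3,5-dimethoxyphenyl)-3-[4-(benzyloxy)-3-methoxyphenyl]prop-2-enoic acid | COc1cc(/C=C(/C(=O)O)c2cc(OC)c(OC(C)=O)c(OC)c2)ccc1OCc1ccccc1 | intermediate
5 | (2S)-2-(4-acetoxy-3,5-dimethoxyphenyl)-3-[4-(benzyloxy)-3-methoxyphenyl]propanoic acid | COc1cc(C[C@H](C(=O)O)c2cc(OC)c(OC(C)=O)c(OC)c2)ccc1OCc1ccccc1 | intermediate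
6 | 4-[(2S)-1-[4-(benzyloxy)-3-methoxyphenyl]-3-hydroxypropan-2-yl]-2,6-dimethoxyphenyl acetate | COc1cc(C[C@H](CO)c2cc(OC)c(OC(C)=O)c(OC)c2)ccc1OCc1ccccc1 | intermediate
7 | tert-butyl (2S)-2-(4-acetoxy-3,5-dimethoxyphenyl)-3-[4-(benzyloxy)-3-methoxyphenyl]propyl carbonate | COc1cc(C[C@H](COC(=O)OC(C)(C)C)c2cc(OC)c(OC(C)=O)c(OC)c2)ccc1OCc1ccccc1 | intermediate
8 | C1 para-alkoxybenzyl cation of 7 (formed in the flask) | COc1cc([CH+][C@H](COC(=O)OC(C)(C)C)c2cc(OC)c(OC(C)=O)c(OC)c2)ccc1OCc1ccccc1 | intermediate
9 | (4S,5S)-2-tert-butoxy-4,5-diaryl-1,3-dioxan-2-ylium ion (formed in the flask) | COc1cc([C@H]2O[C+](OC(C)(C)C)OC[C@@H]2c3cc(OC)c(OC(C)=O)c(OC)c3)ccc1OCc4ccccc4 | intermediate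
10 | (4S,5S)-4-[4-(benzyloxy)-3-methoxyphenyl]-5-(4-acetoxy-3,5-dimethoxyphenyl)-1,3-dioxan-2-one (trans) | COc1cc([C@H]2OC(=O)OC[C@@H]2c3cc(OC)c(OC(C)=O)c(OC)c3)ccc1OCc4ccccc4 | intermediate
11 | (1S,2S)-1-[4-(benzyloxy)-3-methoxyphenyl]-2-(4-hydroxy-3,5-dimethoxyphenyl)propane-1,3-diol | COc1cc([C@@H](O)[C@H](CO)c2cc(OC)c(O)c(OC)c2)ccc1OCc1ccccc1 | intermediate
12 | (1S,2S)-1-(4-hydroxy-3-methoxyphenyl)-2-(4-hydroxy-3,5-dimethoxyphenyl)propane-1,3-diol | COc1cc([C@@H](O)[C@H](CO)c2cc(OC)c(O)c(OC)c2)ccc1O | target

Total step count: 7. Longest linear sequence: 7 steps (1 or 2 to 12).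

Steps most likely to fail

1. Step 5 (proposed new method). The C1 cation may lose the C2 proton to a conjugated stilbene faster than the carbonate closes, hydride abstraction from a plain benzylic methylene may be sluggish, or the released tert-butyl cation may alkylate ring B. The fallback is an auxiliary-controlled anti-aldol built from known chemistry; it sets out from 2 and 1 and comes back at 11.
   - Homosyringic acid 2 is acetylated (Ac2O, pyridine, then water, passing through 3) to 2-(4-acetoxy-3,5-dimethoxyphenyl)acetic acid F1.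
   - Pivaloyl chloride and Et3N in THF convert it into 2-(4-acetoxy-3,5-dimethoxyphenyl)acetic pivalic anhydride F2, which in the same flask acylates (S)-4-benzyloxazolidin-2-one in the presence of LiCl to give (S)-4-benzyl-3-[2-(4-acetoxy-3,5-dimethoxyphenyl)acetyl]oxazolidin-2-one F3.
   - A MgCl2-catalysed anti-selective aldol of this N-acyl oxazolidinone (Evans auxiliary) with aldehyde 1 (MgCl2 10 mol %, Et3N, Me3SiCl, EtOAc, rt) should give (S)-4-benzyl-3-[(2R,3S)-2-(4-acetoxy-3,5-dimethoxyphenyl)-3-[4-(benzyloxy)-3-methoxyphenyl]-3-(trimethylsilyloxy)propanoyl]oxazolidin-2-one F4. The soft enolisation tolerates the aryl acetate, and the chelated enolate is expected to be attacked on the face away from the benzyl group.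
   - LiBH4 in THF–MeOH at 0 °C removes the auxiliary and the aryl acetate to give (2S,3S)-3-[4-(benzyloxy)-3-methoxyphenyl]-2-(4-hydroxy-3,5-dimethoxyphenyl)-3-(trimethylsilyloxy)propan-1-ol F5, which K2CO3 in methanol desilylates in the same flask to 11.

2. Step 2. Enantioface discrimination on a trisubstituted 2,3-diarylacrylic acid may be insufficient, the sense of induction may be opposite to the one assumed, or turnover may be slow. The fallback replaces catalyst control by separation: it sets out from 4 and comes back at 5. Non-selective hydrogenation (H2 20 bar, [Rh(cod)(dppb)]BF4, MeOH, which spares the benzyl ether) gives racemic 2-(4-acetoxy-3,5-dimethoxyphenyl)-3-[4-(benzyloxy)-3-methoxyphenyl]propanoic acid F6, which is resolved by preparative chromatography on a chiral stationary phase; the (S) antipode is 5.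

3. Step 7. Hydrogenolytic loss of the benzylic C1 hydroxyl (para to the phenol that is being freed) or acid-induced epimerisation at C1 through a quinone methide could occur on an acidic catalyst batch or on over-reaction. The fallback replaces catalytic hydrogenolysis by single-electron reductive debenzylation; it sets out from 11 and comes back at 12 with no new compound. Treatment with excess lithium naphthalenide (LiC10H8, THF, −40 °C, then aq. NH4Cl) cleaves the aryl benzyl ether while C1 carries an alkoxide, which cannot leave.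

Further compounds
F1 | step 5 | 2-(4-acetoxy-3,5-dimethoxyphenyl)acetic acid | COc1cc(CC(=O)O)cc(OC)c1OC(C)=O
F2 | step 5 | 2-(4-acetoxy-3,5-dimethoxyphenyl)acetic pivalic anhydride (not isolated) | COc1cc(CC(=O)OC(=O)C(C)(C)C)cc(OC)c1OC(C)=O
F3 | step 5 | (S)-4-benzyl-3-[2-(4-acetoxy-3,5-dimethoxyphenyl)acetyl]oxazolidin-2-one | COc1cc(CC(=O)N2[C@@H](Cc3ccccc3)COC2=O)cc(OC)c1OC(C)=O
F4 | step 5 | (S)-4-benzyl-3-[(2R,3S)-2-(4-acetoxy-3,5-dimethoxyphenyl)-3-[4-(benzyloxy)-3-methoxyphenyl]-3-(trimethylsilyloxy)propanoyl]oxazolidin-2-one | COc1cc([C@@H](O[Si](C)(C)C)[C@H](C(=O)N2[C@@H](Cc3ccccc3)COC2=O)c2cc(OC)c(OC(C)=O)c(OC)c2)ccc1OCc1ccccc1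
F5 | step 5 | (2S,3S)-3-[4-(benzyloxy)-3-methoxyphenyl]-2-(4-hydroxy-3,5-dimethoxyphenyl)-3-(trimethylsilyloxy)propan-1-ol (not isolated) | COc1cc([C@@H](O[Si](C)(C)C)[C@H](CO)c2cc(OC)c(O)c(OC)c2)ccc1OCc1ccccc1
F6 | step 2 | racemic 2-(4-acetoxy-3,5-dimethoxyphenyl)-3-[4-(benzyloxy)-3-methoxyphenyl]propanoic acid | COc1cc(CC(C(=O)O)c2cc(OC)c(OC(C)=O)c(OC)c2)ccc1OCc1ccccc1
F0 | step 7 | none | none
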